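Amounts first: what each flask was charged with, and what the two earlier runs read.

| flask | first end groups | second end groups | remark | time |
|---|---|---|---|---|
| violet | 0.020 M | 0.045 M | run made earlier |  |
| amber | 0.11 M | 0.045 M | run made earlier |  |
| north | 0.030 M | 0.0450 M |  | 30 min |
| east | 0.050 M | 0.0450 M |  | 30 min |
| north-east | 0.080 M | 0.0450 M |  | 30 min |
| south | 0.12 M | 0.0450 M |  | 30 min |

- violet (time / min: links / %, first end groups / %): 4.00: 69.4, 0.5; 8.00: 70.0, 0.9; 12.0: 68.3, 1.5; 15.0: 70.9, 0.9; 20.0: 71.0, 0; 25.0: 67.6, 0; 30.0: 68.6, 0.2
- amber (time / min: links / %, first end groups / %): 2.50: 20.5, 54.3; 4.00: 22.5, 53.9; 6.00: 22.6, 53.8; 8.00: 23.6, 52.0; 12.0: 23.2, 52.7; 20.0: 20.2, 53.2; 30.0: 20.8, 51.9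

(scatter of a reading: 1 percentage point)

- the earlier runs were read with a standard deviation of 1 percentage point
- a reading or a percentage of links counts all its forms, free or not
- the concentration of links that is asked is that of its free form alone
- "hardly changes" means that all values lie within two and a half points (for a concentration: within two and a half percent of the largest)
- a reading of first end groups is of its free form alone

1. [links] (only what is free in solution) at the end for north, east, north-east, south, in this order
2. the shape of the row from first to last (rises all the way / falls all the way / falls, then rises / hardly changes / rises, then falls)

**How many links can the charge of second end groups give?** Amber holds first end groups in excess, 0.11 M against 0.045 M, so I take second end groups as its limiting reagent, and its links read between 20.2% and 23.6% from 2.50 min to 30.0 min. The mean of those readings, times the charge, gives 0.0241 M. I call this the link ceiling, the links, free and held, that this charge of second end groups yields.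

**Is the ceiling what is asked?** No: a reading counts held links and the question counts free ones. Amber reads 0.0584 M of free first end groups. No run reads second end groups, so I assume one is used per first end group. That leaves 0.00657 M of first end groups sitting on links, and a binding constant reading about 6.42 L mol⁻¹.

**And below the second charge?** In north, first end groups are limiting, and violet's share of 69.4% gives 0.0208 M.

**Isn't that share too high?** Somewhat: amber made 53.6% links per second end group used, less than violet, and north uses more second end groups than violet.

**Your row?** Above the second charge I divide the ceiling by one plus the binding constant times the excess of first end groups. This gives 0.0234 M, 0.0197 M and 0.0163 M, after 0.0208 M: it rises, then falls.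

The forecast differs: 0.0209 M, 0.0174 M, 0.0103 M, 0.0062 M, so the row falls all the way, on the ground “This fits a fixed 70:30 split if the side product uses two second end groups”.

The flasks give 0.0198 M, 0.0238 M, 0.0203 M, 0.0170 M: the row rises, then falls.

    first end groups + second end groups → links (k = 1.50 L mol⁻¹ s⁻¹)
    first end groups + second end groups → rings, rate k2*[first end groups] as long as [second end groups] is above zero (k = 0.0220 s⁻¹)
    first end groups + links ⇌ idle adduct, settled at all times (K = 6.50 L mol⁻¹)

In north the links step outran the rings step by 3.0 to one just after the start, and by 2.1 to one at 0.136 min, and the flask ended with 65.8% links against 34.2% rings. South, with second end groups down to 0%, had 0.0170 M of free links, 0.00710 M under the ceiling, and 0.00745 M of idle adduct.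

Readings and results were computed from invented constants; the scatter is artificial.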